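**Retrosynthetic overview**
1. Target 22 is a 14-membered carbocycle (ring A, cembrane numbering C1–C14) fused at C1/C2 to a 2,5-dihydrofuran (ring B: O, C2, C1=C15, C16). The last two steps only adjust C17 (ester → CH2OH → CH2OAc).
2. Ring B is cut at O–C16 and C1=C15 in one operation: oxa-Michael/intramolecular Horner–Wadsworth–Emmons annulation of the macrocyclic (2S)-acyloin 16 with trimethyl 2-phosphonoacrylate 17. The enabling feature is that the ring-B oxygen sits on C2 directly beside C1, one end of the tetrasubstituted C1=C15 alkene, so O–C2–C1 is a latent α-hydroxy ketone; C15, with its two oxygenated one-carbon arms (C16H2–O and C17H2–OAc), is the α-carbon of an acrylate.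
3. Ring A is closed at C13–C14 by zerovalent-palladium allylic alkylation of a β-keto ester; the ester is an activating group and is removed by decarboxylation.
4. The open chain comes from (2E,6E)-farnesyl acetate: SeO2 oxidation of the terminal E-methyl, regioselective Shi epoxidation of the central alkene (C7/C8), asymmetric alkynylation of the enal with methyl propiolate (sets C2, brings C1 and C14), hydration of the ynoate.
5. Ring order: epoxide (step 3) → ring A (step 9) → ring B (step 12).

Key step: step 12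

Remark: the SMILES is read as (2S,7S,8S) with both ring alkenes E. Ring compounds carry cembrane numbering (C1 ketone/alkene carbon, C2 carbinol carbon, C3=C4 and C11=C12 alkenes, C7/C8 epoxide, C15–C17 the three carbons added in step 12); open-chain compounds carry farnesane or pentadecane numbering.

**Step 1**
Reactants: 1 (2E,6E)-farnesyl acetate
Product: 2 (2E,6E,10E)-12-hydroxyfarnesyl acetate
Conditions: SeO2 (0.3 equiv), t-BuOOH (3 equiv), salicylic acid (0.1 equiv), CH2Cl2, 0 °C → rt
Reagents that add atoms: selenium dioxide, O=[Se]=O (oxygen carrier, reoxidised by tert-butyl hydroperoxide, CC(C)(C)OO)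
Why: SeO2 allylic oxidation (ene reaction, then [2,3]-sigmatropic shift) should take the E-methyl of the terminal, most electron-rich alkene, the C2=C3 alkene being deactivated by the allylic acetate, and give the E-allylic alcohol.

**Step 2**
Reactants: 2 (2E,6E,10E)-12-hydroxyfarnesyl acetate
Product: 3 (2E,6E,10E)-1-acetoxy-3,7,11-trimethyldodeca-2,6,10-trien-12-yl pivalate
Conditions: t-BuCOCl (1.2 equiv), pyridine, DMAP (cat.), CH2Cl2, 0 °C
Reagents that add atoms: pivaloyl chloride, CC(C)(C)C(Cl)=O
Why: acylation of the primary alcohol gives a pivalate that deactivates the C10=C11 alkene for step 3, survives the acetate cleavage of step 4 and is the leaving group of step 9.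

**Step 3**
Reactants: 3 (2E,6E,10E)-1-acetoxy-3,7,11-trimethyldodeca-2,6,10-trien-12-yl pivalate
Product: 4 (2E,6S,7S,10E)-1-acetoxy-6,7-epoxy-3,7,11-trimethyldodeca-2,10-dien-12-yl pivalate
Conditions: 1,2:4,5-di-O-isopropylidene-β-L-erythro-2,3-hexodiulo-2,6-pyranose (L-fructose-derived Shi ketone, 0.3 equiv), KHSO5 (as 2KHSO5·KHSO4·K2SO4, 1.4 equiv), K2CO3, Bu4NHSO4 (cat.), Na2B4O7 buffer pH 10.5, MeCN–CH2(OMe)2–H2O, −10 → 0 °C
Reagents that add atoms: potassium peroxymonosulfate, [K+].[O-]S(=O)(=O)OO
Why: Shi epoxidation by the chiral dioxirane should pick the central alkene because both outer alkenes carry an electron-withdrawing allylic ester, and the spiro transition state of the L-fructose-derived ketone (mirror image of the D-fructose catalyst, which gives R,R epoxides from E-trisubstituted alkenes) should set 6S,7S, the C7/C8 centres of the target.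

**Step 4**
Reactants: 4 (2E,6S,7S,10E)-1-acetoxy-6,7-epoxy-3,7,11-trimethyldodeca-2,10-dien-12-yl pivalate
Product: 5 (2E,6S,7S,10E)-6,7-epoxy-1-hydroxy-3,7,11-trimethyldodeca-2,10-dien-12-yl pivalate
Conditions: K2CO3 (0.2 equiv), MeOH, 0 °C
Reagents that add atoms: none
Why: base-catalysed transesterification should remove the unhindered acetate well before the pivalate, and the epoxide is inert to methoxide at this temperature.

**Step 5**
Reactants: 5 (2E,6S,7S,10E)-6,7-epoxy-1-hydroxy-3,7,11-trimethyldodeca-2,10-dien-12-yl pivalate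
Product: 6 (2E,6S,7S,10E)-6,7-epoxy-3,7,11-trimethyl-1-oxododeca-2,10-dien-12-yl pivalate
Conditions: MnO2 (15 equiv), CH2Cl2, rt
Reagents that add atoms: none
Why: MnO2 oxidises only the allylic alcohol, under neutral conditions that should leave the epoxide and the E geometry of the enal untouched.

**Step 6**
Reactants: 6 (2E,6S,7S,10E)-6,7-epoxy-3,7,11-trimethyl-1-oxododeca-2,10-dien-12-yl pivalate; 7 methyl propiolate
Product: 8 methyl (4S,5E,9S,10S,13E)-9,10-epoxy-4-hydroxy-6,10,14-trimethyl-15-(pivaloyloxy)pentadeca-5,13-dien-2-ynoate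
Conditions: 7 (3 equiv), Me2Zn (3 equiv), (R,R)-ProPhenol (0.2 equiv), Ph3PO (0.4 equiv), toluene, 0–4 °C; aq. NH4Cl
Reagents that add atoms: none
Why: catalytic asymmetric alkynylation, in which the zinc alkynylide made from 7 and Me2Zn must be delivered inside the dinuclear zinc–ProPhenol complex to the Re face of the enal to give the 4S carbinol (C2 of the target); the (R,R)-ligand is expected to have this sense, and its mirror image is taken if Mosher ester analysis shows the opposite.

**Step 7**
Reactants: 8 methyl (4S,5E,9S,10S,13E)-9,10-epoxy-4-hydroxy-6,10,14-trimethyl-15-(pivaloyloxy)pentadeca-5,13-dien-2-ynoate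
Product: 9 methyl (4S,5E,9S,10S,13E)-4-(tert-butyldimethylsilyloxy)-9,10-epoxy-6,10,14-trimethyl-15-(pivaloyloxy)pentadeca-5,13-dien-2-ynoate
Conditions: TBSCl (1.5 equiv), imidazole (3 equiv), DMF, 0 °C → rt
Reagents that add atoms: tert-butyldimethylsilyl chloride, CC(C)(C)[Si](C)(C)Cl
Why: silylation blocks the carbinol so that it cannot lactonise to a tetronate in step 8 or act as a nucleophile in step 9.

**Step 8**
Reactants: 9 methyl (4S,5E,9S,10S,13E)-4-(tert-butyldimethylsilyloxy)-9,10-epoxy-6,10,14-trimethyl-15-(pivaloyloxy)pentadeca-5,13-dien-2-ynoate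
Product: 11 methyl (4S,5E,9S,10S,13E)-4-(tert-butyldimethylsilyloxy)-9,10-epoxy-6,10,14-trimethyl-3-oxo-15-(pivaloyloxy)pentadeca-5,13-dienoate, via enamino ester 10 (not isolated)
Conditions: pyrrolidine (1.2 equiv), MeCN, 0 °C → rt; then AcOH–NaOAc buffer (pH 5), THF–H2O, rt
Reagents that add atoms: water, O
Why: conjugate addition of the secondary amine to the ynoate puts nitrogen on C3 only, and mild hydrolysis of the resulting β-enamino ester gives the β-keto ester (formal regioselective hydration) at a pH the trisubstituted epoxide and the silyl ether should tolerate.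

**Step 9**
Reactants: 11 methyl (4S,5E,9S,10S,13E)-4-(tert-butyldimethylsilyloxy)-9,10-epoxy-6,10,14-trimethyl-3-oxo-15-(pivaloyloxy)pentadeca-5,13-dienoate
Product: 13 methyl (2S,3E,7S,8S,11E)-2-(tert-butyldimethylsilyloxy)-7,8-epoxy-4,8,12-trimethyl-1-oxocyclotetradeca-3,11-diene-14-carboxylate (both C14 epimers), via sodium enolate 12 (not isolated)
Conditions: NaH (1.05 equiv), THF, 0 °C; then syringe-pump addition (10 h) to Pd(PPh3)4 (0.1 equiv), Ph2PCH2CH2PPh2 (0.1 equiv), THF, 65 °C, final 2 mM
Reagents that add atoms: none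
Why: Tsuji–Trost macrocyclisation, in which zerovalent palladium ionises the allylic pivalate and the soft β-keto ester enolate attacks the unsubstituted terminus of the syn π-allyl complex, which should give the 14-membered ring with the E alkene retained, while the enolate at C14 shields C2 from deprotonation.

**Step 10**
Reactants: 13 methyl (2S,3E,7S,8S,11E)-2-(tert-butyldimethylsilyloxy)-7,8-epoxy-4,8,12-trimethyl-1-oxocyclotetradeca-3,11-diene-14-carboxylate
Product: 15 (2S,3E,7S,8S,11E)-2-(tert-butyldimethylsilyloxy)-7,8-epoxy-4,8,12-trimethylcyclotetradeca-3,11-dien-1-one, via keto acid 14 (not isolated)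
Conditions: Me3SnOH (6 equiv, returned as such on aqueous work-up), ClCH2CH2Cl, 80 °C; cold dilute aq. KHSO4 wash; toluene, 50 °C
Reagents that add atoms: none
Why: Me3SnOH cleaves the methyl ester under nearly neutral conditions that spare the epoxide, the silyl ether and the C2 centre, and the β-keto acid should lose CO2 on gentle warming to leave the activating group removed.

**Step 11**
Reactants: 15 (2S,3E,7S,8S,11E)-2-(tert-butyldimethylsilyloxy)-7,8-epoxy-4,8,12-trimethylcyclotetradeca-3,11-dien-1-one
Product: 16 (2S,3E,7S,8S,11E)-7,8-epoxy-2-hydroxy-4,8,12-trimethylcyclotetradeca-3,11-dien-1-one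
Conditions: Bu4NF (1.5 equiv), AcOH (1.5 equiv), THF, 0 °C → rt
Reagents that add atoms: none
Why: acetic-acid-buffered fluoride removes the silyl group without generating a free alkoxide, so the acyloin should be released without epimerisation at C2 or α-ketol shift.

**Step 12**
Reactants: 16 (2S,3E,7S,8S,11E)-7,8-epoxy-2-hydroxy-4,8,12-trimethylcyclotetradeca-3,11-dien-1-one; 17 trimethyl 2-phosphonoacrylate
Product: 20 methyl (2S,3E,7S,8S,11E)-2,16:7,8-diepoxycembra-1(15),3,11-trien-17-oate (ring B = 2,5-dihydrofuran-3-carboxylate fused at C1/C2), via sodium alkoxide 18 (not isolated), via phosphonate carbanion 19 (not isolated)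
Conditions: 17 (1.5 equiv), THF, −20 °C; NaH (1.0 equiv) added in portions; −20 → 0 °C
Reagents that add atoms: none
Why: The alkoxide 18 adds to the unsubstituted β-carbon of the doubly activated acrylate (oxa-Michael, O–C16), and the phosphonate-stabilised carbanion 19 then attacks the neighbouring C1 ketone and collapses through the oxaphosphetane with loss of sodium dimethyl phosphate (Horner–Wadsworth–Emmons, C1=C15). The closest known reaction type is the tandem Michael/intramolecular olefination of α-hydroxy ketones with 2-phosphonoacrylates or vinylphosphonium salts to give 2,5-dihydrofurans. Ring B is closed by 5-exo-trig addition of the carbanion to the C1 carbonyl and the elimination then places the alkene inside the ring, so its geometry is fixed. No new stereocentre is formed; C2, set in step 6, is carried through, and after the olefination it is no longer α to a ketone. The step needs O- over C-nucleophilicity and an intact C2 and C3=C4: the hydroxyl is by far the most acidic site, 17 is present before the base, only one equivalent of NaH is used at low temperature so that the alkoxide is trapped faster than it can enolise the ketone, and the base ends as non-basic sodium dimethyl phosphate. The ester that activates the acceptor is at the same time C17 at a higher oxidation level, corrected in steps 13 and 14.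

**Step 13**
Reactants: 20 methyl (2S,3E,7S,8S,11E)-2,16:7,8-diepoxycembra-1(15),3,11-trien-17-oate
Product: 21 (2S,3E,7S,8S,11E)-2,16:7,8-diepoxycembra-1(15),3,11-trien-17-ol
Conditions: i-Bu2AlH (2.5 equiv), CH2Cl2, −78 °C; aq. KNaC4H4O6
Reagents that add atoms: none
Why: 1,2-reduction of the unsaturated ester by i-Bu2AlH at low temperature gives the primary allylic alcohol and should leave the trisubstituted epoxide and the allylic ether untouched.

**Step 14**
Reactants: 21 (2S,3E,7S,8S,11E)-2,16:7,8-diepoxycembra-1(15),3,11-trien-17-ol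
Product: 22 (2S,3E,7S,8S,11E)-17-acetoxy-2,16:7,8-diepoxycembra-1(15),3,11-triene
Conditions: Ac2O (1.5 equiv), pyridine, DMAP (cat.), CH2Cl2, 0 °C → rt
Reagents that add atoms: acetic anhydride, CC(=O)OC(C)=O
Why: standard acylation of the primary alcohol under mildly basic conditions gives the target without touching any stereocentre.

**Compound list**
1 | (2E,6E)-farnesyl acetate | CC(C)=CCC/C(C)=C/CC/C(C)=C/COC(C)=O | starting material
2 | (2E,6E,10E)-12-hydroxyfarnesyl acetate | OC/C(C)=C/CC/C(C)=C/CC/C(C)=C/COC(C)=O | intermediate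
3 | (2E,6E,10E)-1-acetoxy-3,7,11-trimethyldodeca-2,6,10-trien-12-yl pivalate | CC(C)(C)C(=O)OC/C(C)=C/CC/C(C)=C/CC/C(C)=C/COC(C)=O | intermediate
4 | (2E,6S,7S,10E)-1-acetoxy-6,7-epoxy-3,7,11-trimethyldodeca-2,10-dien-12-yl pivalate | CC(C)(C)C(=O)OC/C(C)=C/CC[C@]1(C)O[C@H]1CC/C(C)=C/COC(C)=O | intermediate
5 | (2E,6S,7S,10E)-6,7-epoxy-1-hydroxy-3,7,11-trimethyldodeca-2,10-dien-12-yl pivalate | CC(C)(C)C(=O)OC/C(C)=C/CC[C@]1(C)O[C@H]1CC/C(C)=C/CO | intermediate
6 | (2E,6S,7S,10E)-6,7-epoxy-3,7,11-trimethyl-1-oxododeca-2,10-dien-12-yl pivalate | CC(C)(C)C(=O)OC/C(C)=C/CC[C@]1(C)O[C@H]1CC/C(C)=C/C=O | intermediate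
7 | methyl propiolate | C#CC(=O)OC | starting material
8 | methyl (4S,5E,9S,10S,13E)-9,10-epoxy-4-hydroxy-6,10,14-trimethyl-15-(pivaloyloxy)pentadeca-5,13-dien-2-ynoate | CC(C)(C)C(=O)OC/C(C)=C/CC[C@]1(C)O[C@H]1CC/C(C)=C/[C@H](O)C#CC(=O)OC | intermediate
9 | tert-butyldimethylsilyl ether of 8 | CC(C)(C)C(=O)OC/C(C)=C/CC[C@]1(C)O[C@H]1CC/C(C)=C/[C@H](O[Si](C)(C)C(C)(C)C)C#CC(=O)OC | intermediate
10 | methyl (4S)-3-(pyrrolidin-1-yl)-2-enoate from 9 (β-enamino ester, alkene geometry not defined) | CC(C)(C)C(=O)OC/C(C)=C/CC[C@]1(C)O[C@H]1CC/C(C)=C/[C@H](O[Si](C)(C)C(C)(C)C)C(=CC(=O)OC)N1CCCC1 | intermediate (not isolated)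
11 | methyl (4S,5E,9S,10S,13E)-4-(tert-butyldimethylsilyloxy)-9,10-epoxy-6,10,14-trimethyl-3-oxo-15-(pivaloyloxy)pentadeca-5,13-dienoate | CC(C)(C)C(=O)OC/C(C)=C/CC[C@]1(C)O[C@H]1CC/C(C)=C/[C@H](O[Si](C)(C)C(C)(C)C)C(=O)CC(=O)OC | intermediate
12 | sodium enolate of 11 | CC(C)(C)C(=O)OC/C(C)=C/CC[C@]1(C)O[C@H]1CC/C(C)=C/[C@H](O[Si](C)(C)C(C)(C)C)C([O-])=CC(=O)OC.[Na+] | intermediate (not isolated)
13 | methyl (2S,3E,7S,8S,11E)-2-(tert-butyldimethylsilyloxy)-7,8-epoxy-4,8,12-trimethyl-1-oxocyclotetradeca-3,11-diene-14-carboxylate (C14 epimers) | COC(=O)C1C/C(C)=C/CC[C@]2(C)O[C@H]2CC/C(C)=C/[C@H](O[Si](C)(C)C(C)(C)C)C1=O | intermediate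
14 | β-keto acid from 13 (trimethylstannyl ester until the acid wash) | OC(=O)C1C/C(C)=C/CC[C@]2(C)O[C@H]2CC/C(C)=C/[C@H](O[Si](C)(C)C(C)(C)C)C1=O | intermediate (not isolated)
15 | (2S,3E,7S,8S,11E)-2-(tert-butyldimethylsilyloxy)-7,8-epoxy-4,8,12-trimethylcyclotetradeca-3,11-dien-1-one | O=C1CC/C(C)=C/CC[C@]2(C)O[C@H]2CC/C(C)=C/[C@@H]1O[Si](C)(C)C(C)(C)C | intermediate
16 | (2S,3E,7S,8S,11E)-7,8-epoxy-2-hydroxy-4,8,12-trimethylcyclotetradeca-3,11-dien-1-one | O=C1CC/C(C)=C/CC[C@]2(C)O[C@H]2CC/C(C)=C/[C@@H]1O | intermediate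
17 | trimethyl 2-phosphonoacrylate (methyl 2-(dimethoxyphosphoryl)acrylate) | COC(=O)C(=C)P(=O)(OC)OC | starting material
18 | sodium alkoxide of 16 | O=C1CC/C(C)=C/CC[C@]2(C)O[C@H]2CC/C(C)=C/[C@@H]1[O-].[Na+] | intermediate (not isolated)
19 | oxa-Michael adduct of 18 and 17 as its sodium phosphonate carbanion | O=C1CC/C(C)=C/CC[C@]2(C)O[C@H]2CC/C(C)=C/[C@@H]1OC[C-](C(=O)OC)P(=O)(OC)OC.[Na+] | intermediate (not isolated)
20 | methyl (2S,3E,7S,8S,11E)-2,16:7,8-diepoxycembra-1(15),3,11-trien-17-oate | COC(=O)C1=C2CC/C(C)=C/CC[C@]3(C)O[C@H]3CC/C(C)=C/[C@@H]2OC1 | intermediate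
21 | (2S,3E,7S,8S,11E)-2,16:7,8-diepoxycembra-1(15),3,11-trien-17-ol | OCC1=C2CC/C(C)=C/CC[C@]3(C)O[C@H]3CC/C(C)=C/[C@@H]2OC1 | intermediate
22 | (2S,3E,7S,8S,11E)-17-acetoxy-2,16:7,8-diepoxycembra-1(15),3,11-triene | CC(=O)OCC1=C2CC/C(C)=C/CC[C@]3(C)O[C@H]3CC/C(C)=C/[C@@H]2OC1 | target

**Step count**
Total: 14 steps. Longest linear sequence: 14 steps (1 → 22); 7 and 17 are used as purchased.

**Steps most likely to fail**

Step 12. The alkoxide 18 may act as a base before it is trapped, so that C2 epimerises through the enediolate, the acyloin transposes or the C3=C4 bond moves into conjugation; the Michael adduct may also revert faster than the hindered ketone is olefinated. The fallback closes ring B by ring-closing metathesis and never liberates the acyloin. It sets out from 15: Cp2TiMe2 in toluene at 65 °C should give the exocyclic methylene silyl ether F1; Bu4NF in THF the doubly allylic alcohol F2; NaH and excess 3-chloro-2-(chloromethyl)prop-1-ene in THF–DMF the allyl ether chloride F3; and CsOAc in DMF the allylic acetate F4. The second-generation Hoveyda–Grubbs catalyst in toluene at 80 °C should then join the two 1,1-disubstituted alkenes with loss of ethene (the trisubstituted ring alkenes would have to release a disubstituted carbene and should stay out), and the route is rejoined at 22.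

Step 9. Intermolecular allylation may outrun ring closure, the π-allyl complex may lose a proton to give a diene, the enolate may attack the inner allyl terminus (12-membered ring), or the E geometry may be lost by π–σ–π isomerisation. The fallback is a base-mediated substitution on an allylic chloride with no π-allyl intermediate. It sets out from 11: NaOMe in MeOH at 0 °C → rt should remove the pivalate (the β-keto ester is shielded as its enolate) to give the allylic alcohol F5; PPh3 and CCl4 at rt the allylic chloride F6; and Cs2CO3 with NaI in MeCN at 60 °C under slow addition and high dilution should close the ring by C-alkylation, which comes back to the route at 13.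

Step 6. Facial selectivity may be poor with this β,β-disubstituted enal, which would give C2 epimers that the remote epoxide will not allow to be separated. The fallback sets C2 by reduction instead of addition. It sets out from 6: the lithium acetylide of 7 (LiN(SiMe3)2, THF, −78 °C) should give the C2-epimeric carbinols F7; MnO2 in CH2Cl2 the alkenyl alkynyl ketone F8; and (S)-Alpine-borane (B-isopinocampheyl-9-borabicyclo[3.3.1]nonane from (−)-α-pinene) in THF at rt, which treats the alkynyl group as the small substituent, should give the 4S carbinol and come back to the route at 8.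

**Further compounds**
F1 | step 12 | (2S,3E,7S,8S,11E)-2-(tert-butyldimethylsilyloxy)-7,8-epoxy-4,8,12-trimethyl-1-methylenecyclotetradeca-3,11-diene | C=C1CC/C(C)=C/CC[C@]2(C)O[C@H]2CC/C(C)=C/[C@@H]1O[Si](C)(C)C(C)(C)C
F2 | step 12 | (2S,3E,7S,8S,11E)-7,8-epoxy-4,8,12-trimethyl-1-methylenecyclotetradeca-3,11-dien-2-ol | C=C1CC/C(C)=C/CC[C@]2(C)O[C@H]2CC/C(C)=C/[C@@H]1O
F3 | step 12 | 2-(chloromethyl)allyl ether of F2 | C=C1CC/C(C)=C/CC[C@]2(C)O[C@H]2CC/C(C)=C/[C@@H]1OCC(=C)CCl
F4 | step 12 | 2-(acetoxymethyl)allyl ether of F2 | C=C1CC/C(C)=C/CC[C@]2(C)O[C@H]2CC/C(C)=C/[C@@H]1OCC(=C)COC(C)=O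
F5 | step 9 | methyl (4S,5E,9S,10S,13E)-4-(tert-butyldimethylsilyloxy)-9,10-epoxy-15-hydroxy-6,10,14-trimethyl-3-oxopentadeca-5,13-dienoate | OC/C(C)=C/CC[C@]1(C)O[C@H]1CC/C(C)=C/[C@H](O[Si](C)(C)C(C)(C)C)C(=O)CC(=O)OC
F6 | step 9 | methyl (4S,5E,9S,10S,13E)-4-(tert-butyldimethylsilyloxy)-15-chloro-9,10-epoxy-6,10,14-trimethyl-3-oxopentadeca-5,13-dienoate | ClC/C(C)=C/CC[C@]1(C)O[C@H]1CC/C(C)=C/[C@H](O[Si](C)(C)C(C)(C)C)C(=O)CC(=O)OC
F7 | step 6 | methyl (5E,9S,10S,13E)-9,10-epoxy-4-hydroxy-6,10,14-trimethyl-15-(pivaloyloxy)pentadeca-5,13-dien-2-ynoate (both C4 epimers) | CC(C)(C)C(=O)OC/C(C)=C/CC[C@]1(C)O[C@H]1CC/C(C)=C/C(O)C#CC(=O)OC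
F8 | step 6 | methyl (5E,9S,10S,13E)-9,10-epoxy-6,10,14-trimethyl-4-oxo-15-(pivaloyloxy)pentadeca-5,13-dien-2-ynoate | CC(C)(C)C(=O)OC/C(C)=C/CC[C@]1(C)O[C@H]1CC/C(C)=C/C(=O)C#CC(=O)OC
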